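## Structural features

Artoindonesianin R (16) is an achiral 3-prenylflavone: a 4H-chromen-4-one (benzo ring A fused to pyranone ring C) with an aryl group (ring B) at C2 and a 3-methylbut-2-enyl chain at C3. Ring A has free hydroxyls at C5 and C7, which together with the ring oxygen on C8a form a 1,3,5-trioxygenated array around C4a. Ring B is joined through C1' and carries methoxy groups at C2' and C4' and a free hydroxyl at C5'. There are no stereocentres, so the problems are constitutional: three phenols must stay distinct from two methyl ethers, and aryl and prenyl must sit on the correct carbons of the tetrasubstituted C2=C3 bond, which is crowded by the ortho methoxy group of ring B. The fragile parts are the trisubstituted prenyl alkene (acid, hydrogenation, electrophilic oxidants), the electron-rich ring A (C-alkylation at C6 and C8 once its phenols are free) and C2 of the pyranone, a vinylogous ester carbon open to hard nucleophiles. The real difficulty is to close ring C with full substitution at C2 and C3 and to bring in the ring A oxygens without a series of differentiated phenol protections and without acid at the end. The key step uses the local twofold symmetry of ring A: since C5, C7 and C8a are all oxygenated, ring A can enter as a 2,4,6-trifluorobenzoyl group. Either ortho fluoride can then be displaced to form O1–C8a, and the two fluorides left over lie at C5 and C7, ortho and para to the C4 carbonyl, ready for exchange against oxygen.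

## Logic of the disconnections

16 from 15: the three phenolic O–H groups (O5, O7, O5') are traced back to three O–allyl bonds. One common masking group, orthogonal to the two methyl ethers and removable without acid, hydrogen or strong Lewis acid, protects the prenyl alkene and gives a single final deprotection. The forward step must remove three allyl groups with zerovalent palladium and a scavenger fast enough to stop the allyl fragment returning to a carbon of ring A.

15 from 12 and two equivalents of 13: the C5–O and C7–O bonds are cut. Both carbons are ortho or para to the C4 carbonyl, so each oxygen can come from one molecule of 13 by nucleophilic aromatic substitution of fluoride. This reduces ring A to a symmetrical trifluoroaryl unit with no phenols to differentiate. The forward step must drive the second substitution to completion on a ring already deactivated by the first alkoxy group, without addition at C2.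

12 from 9 and 10: the C3–C4 and O1–C8a bonds are cut. This removes ring C in one operation and leaves a ketone that already holds every ring B substituent and the prenyl chain, plus a commercial acid chloride. The forward step needs acylation of a hindered enolate at carbon, a second equivalent of base for the more acidic diketone, and ring closure through oxygen onto an ortho C–F carbon.

9 from 4 and 7: the C1'–C(=O) bond is cut into an aryl anion and an acyl cation equivalent. Bringing the whole 5-methylhex-4-enoyl chain in at once avoids monoalkylation of a methyl ketone and its risk of double alkylation. The forward step needs a bromine–lithium exchange that tolerates the allyl ether and a single addition to the amide.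

7 from 5: the amide C–N bond is cut. It only activates a commercial acid as an acyl donor that stops at the ketone stage. The demand is a mild amidation that leaves the alkene alone.

4 from 3: the O–allyl bond on ring B is cut. The protecting group is chosen to match the nucleophile 13 used later. The demand is an ordinary phenol alkylation.

3 from 1: the C5'–O bond is traced to a C–CHO bond. In 1 the formyl carbon, the two methoxy groups and the bromine already stand in the positions of C5', C4', C2' and C1', so one oxidative aryl migration sets the whole ring B pattern. The demand is clean aryl over hydride migration, which the ortho and para methoxy groups secure.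

## Other disconnections considered

Alternative 1: The cut runs through C2–C1' and C3–C1'', with rings A and C present from the start as 5,7-bis(methoxymethoxy)chromone A1. In the forward key step the ring B arylmagnesium bromide A2 would add to C2 of A1 under CuBr·SMe2 catalysis. The enolate would then be alkylated at C3 by prenyl bromide A3 in the same flask, which should give the racemic trans flavanone A4. Dehydrogenation across C2–C3 and removal of three MOM groups would follow.
- In favour: it is a three-component coupling, ring A arrives with its oxygens in place, and no substitution on a formed chromone is needed.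
- Against: no ring is closed, and two stereocentres are made only to be destroyed by an extra oxidation that must spare the prenyl group and two electron-rich rings. The chromanone enolate can open by β-elimination of the ring A phenoxide. A magnesium enolate is a weak partner for an allylic bromide, and residual arylcopper species can couple with A3 directly. The final MOM cleavage needs acid next to the prenyl alkene.
- Comparison: in skeletal bonds per flask (two) it is the equal of the chosen key step, and in convergence on ring A it is the better. It is the weaker on oxidation level, on the end-game conditions and slightly on step count (about eight to nine against seven).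

Alternative 2: The cut is C3–C4 alone, in the racemic aldehyde A5, a 2-(1-aryl-5-methylhex-4-en-2-ynyloxy)benzaldehyde. In the forward key step a thiazolium-derived carbene with K2CO3 would form a Breslow intermediate that adds 6-exo to the alkyne. This should give the (E)-3-alkylidene flavanone A6. A 1,3-hydrogen shift from C2 to C1'' would then be needed to reach the flavone, followed by MOM removal.
- In favour: the C–C bond formation is catalytic and metal-free. A6 is an isomer of the protected flavone, so no oxidant is required; on oxidation-state economy it is better than alternative 1 and the equal of the chosen plan. Like the chosen plan it makes C4 from an acyl carbon.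
- Against: A5 requires a secondary ether that is both benzylic and propargylic on an electron-rich ring and is therefore prone to ionisation. It must be made from a hindered, hydrogen-bonded salicylaldehyde. The electron-rich aldehyde is a reluctant partner for the carbene, and K2CO3 can isomerise the propargylic ether to an allene. The later hydrogen shift must protonate C1'' and not C3'', which would give the conjugated 3-(3-methylbut-1-enyl) isomer.
- Comparison: the chosen plan carries the prenyl group in intact and forms two bonds in its key step where this forms one. The alternative is longer (about ten steps).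

Alternative 3: Four bonds of ring A are cut (C8–C8a, C7–C8, C5–C6, C4a–C5), leading back to the pyranonyl diazoketone A7 and the siloxyalkyne A8. In the forward key step photochemical Wolff rearrangement of A7 would give a vinylketene that adds A8. Four-electron opening of the cyclobutenone and six-electron electrocyclisation onto pyranone C5 would follow. After tautomerisation this should give the 5-hydroxy-7-silyloxy-6-silyl flavone A9.
- In favour: ring A is built regiospecifically with four C–C bonds in one operation, which is better than the chosen key step in bonds formed. The C5 hydroxyl emerges free, and the regiochemical certainty equals that of the symmetric trifluoroaryl unit.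
- Against: A7 is a fully substituted 2-aryl-3-prenyl-4-pyranone-6-carbonyl compound that needs about as many steps as the whole chosen route, plus diazo chemistry. The pyranone chromophore competes for light. The electrocyclisation must interrupt the cross-conjugated pyranone. The C6 silyl group and two silyl ethers must afterwards be removed, the carbon-bound silicon by protodesilylation in the presence of the prenyl alkene.
- Comparison: the key step is mechanistically richer, but the route is clearly longer (twelve steps or more) and less safe at the end.

Key step: step 5

Remark on the chemistry: 5-methylhex-4-enoic acid (5) is assumed to be purchasable. The structures of 9 and 12 were checked against ring B of 16 (formyl carbon of 1 becomes C5', brominated carbon becomes C1') and need no correction. The C7 fluoride is assumed to be displaced before the C5 fluoride. Step 6 consumes two molecules of allyl alcohol per molecule of 12.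

## Route

Step 1
Reactants: 1 5-bromo-2,4-dimethoxybenzaldehyde
Product: 3 5-bromo-2,4-dimethoxyphenol, via aryl formate 2 (not isolated)
Conditions: mCPBA, CH2Cl2, 0 °C to rt; aq. NaHCO3 wash; then K2CO3 (cat.), MeOH, rt
Reagents that add atoms: mCPBA, O=C(OO)c1cccc(Cl)c1
Why: Dakin-type oxidation run as a Baeyer–Villiger reaction: the peracid adds to the aldehyde and the aryl group, a good migrating group because of its ortho and para methoxy substituents, shifts to oxygen to give formate 2, which K2CO3 in methanol cleaves by transesterification. The aryl bromide and the methyl ethers are inert to both reagents.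

Step 2
Reactants: 3 5-bromo-2,4-dimethoxyphenol
Product: 4 1-(allyloxy)-5-bromo-2,4-dimethoxybenzene
Conditions: allyl bromide, K2CO3, DMF, rt
Reagents that add atoms: allyl bromide, C=CCBr
Why: Williamson ether synthesis: the phenoxide of 3 displaces bromide from allyl bromide in an SN2 reaction. The allyl ether survives organolithium, amide base and alkoxide and can later be removed together with the ring A allyl ethers.

Step 3
Reactants: 5 5-methylhex-4-enoic acid
Product: 7 N-methoxy-N,5-dimethylhex-4-enamide, via acyl imidazolide 6 (not isolated)
Conditions: CDI, CH2Cl2, rt; then MeNH(OMe)·HCl, rt
Reagents that add atoms: N,O-dimethylhydroxylamine hydrochloride, CNOC.Cl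
Why: Amide formation through an activated acyl imidazolide: CDI converts 5 into 6 with loss of CO2, and N,O-dimethylhydroxylamine displaces imidazole to give the Weinreb amide. The trisubstituted alkene is untouched.

Step 4
Reactants: 4 1-(allyloxy)-5-bromo-2,4-dimethoxybenzene; 7 N-methoxy-N,5-dimethylhex-4-enamide
Product: 9 1-[5-(allyloxy)-2,4-dimethoxyphenyl]-5-methylhex-4-en-1-one, via aryllithium 8 (not isolated)
Conditions: 4, n-BuLi, THF, −78 °C; then 7, −78 to 0 °C; aq. NH4Cl
Reagents that add atoms: none
Why: Bromine–lithium exchange on 4 is fast at −78 °C and places lithium on the carbon that becomes C1'; aryllithium 8 adds once to 7 because the five-membered lithium chelate of the tetrahedral adduct survives until the aqueous quench (Weinreb ketone synthesis). The prenyl chain arrives complete, so no alkylation of a methyl ketone with its risk of double alkylation is needed.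

Step 5
Reactants: 9 1-[5-(allyloxy)-2,4-dimethoxyphenyl]-5-methylhex-4-en-1-one; 10 2,4,6-trifluorobenzoyl chloride
Product: 12 2-[5-(allyloxy)-2,4-dimethoxyphenyl]-5,7-difluoro-3-(3-methylbut-2-enyl)-4H-chromen-4-one, via lithium diketone enolate 11 (not isolated)
Conditions: LiN(SiMe3)2 (2.2 equiv), THF, −78 °C; 10, −78 °C to rt; then DMF, 60 °C
Reagents that add atoms: none
Why: LiN(SiMe3)2 converts 9 into its lithium enolate, which attacks acid chloride 10 at carbon in a crossed Claisen-type acylation (C3–C4); the 2-prenyl-1,3-diketone is at once deprotonated by the second equivalent of base, and any enol ester from O-acylation is funnelled to the same diketone enolate by acyl transfer to further enolate. The chelated diketone enolate 11 then closes ring C through the oxygen on the ring B carbon: it adds to an ortho carbon of the trifluorophenyl ring to give a Meisenheimer intermediate stabilised by the C4 carbonyl and the remaining fluorines, and fluoride is expelled (O1–C8a). The closest known reaction type is the one-flask acylation and intramolecular nucleophilic aromatic substitution of ketone enolates with 2-fluorobenzoyl chlorides that gives chromones and flavones. Ring C closes by addition–elimination through a six-membered transition state, formally 6-endo-trig if C8a=C4a–C4=O is counted as a vinylogous acyl fluoride. No stereocentre is formed, and the enolate geometry is immaterial because C2=C3 ends in an aromatic pyranone. Three selectivities are needed: carbon over oxygen acylation, secured by the lithium counter-ion, low temperature and excess base; oxygen over carbon ring closure, secured by geometry since the central carbon could only form a four-membered ring; and a single site of fluoride loss, secured by the twofold symmetry of the 2,4,6-trifluorophenyl group. The 2'-methoxy group of ring B is the only other conceivable leaving group and is far less activated than fluoride on the trifluorinated ring.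

Step 6
Reactants: 12 2-[5-(allyloxy)-2,4-dimethoxyphenyl]-5,7-difluoro-3-(3-methylbut-2-enyl)-4H-chromen-4-one; 13 allyl alcohol
Product: 15 5,7-bis(allyloxy)-2-[5-(allyloxy)-2,4-dimethoxyphenyl]-3-(3-methylbut-2-enyl)-4H-chromen-4-one, via monofluoride 14 (not isolated)
Conditions: 13 (3 equiv), NaH (2.5 equiv), THF, 0 °C; then 12, rt to 60 °C
Reagents that add atoms: allyl alcohol (second equivalent, delivered like the first as sodium allyloxide), C=CCO
Why: Two successive nucleophilic aromatic substitutions, each by one molecule of sodium allyloxide: C7 and C5 are para and ortho to the C4 carbonyl, so each Meisenheimer adduct is stabilised as an enolate and fluoride is the best leaving group for this mechanism; the para fluoride should react first (14), the ortho fluoride then with help from sodium coordination to the C4 oxygen. C2 is shielded by the aryl and prenyl groups and an alkoxide adduct there can revert, and the new allyl ethers match the ring B protecting group so that one deprotection serves all three.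

Step 7
Reactants: 15 5,7-bis(allyloxy)-2-[5-(allyloxy)-2,4-dimethoxyphenyl]-3-(3-methylbut-2-enyl)-4H-chromen-4-one
Product: 16 artoindonesianin R
Conditions: Pd(PPh3)4 (cat.), morpholine, THF, rt
Reagents that add atoms: none
Why: Zerovalent palladium ionises each aryl allyl ether to a π-allyl palladium cation and a phenoxide, and morpholine captures the allyl fragment irreversibly as 4-allylmorpholine (Tsuji–Trost deallylation). The conditions are neutral to mildly basic, so the prenyl alkene (no allylic leaving group), the methyl ethers and the pyranone are untouched.

## Compound list

1 | 5-bromo-2,4-dimethoxybenzaldehyde | COc1cc(OC)c(Br)cc1C=O | starting material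
2 | 5-bromo-2,4-dimethoxyphenyl formate | COc1cc(OC)c(Br)cc1OC=O | intermediate (not isolated)
3 | 5-bromo-2,4-dimethoxyphenol | COc1cc(OC)c(Br)cc1O | intermediate
4 | 1-(allyloxy)-5-bromo-2,4-dimethoxybenzene | COc1cc(OC)c(Br)cc1OCC=C | intermediate
5 | 5-methylhex-4-enoic acid | CC(C)=CCCC(=O)O | starting material
6 | 1-(5-methylhex-4-enoyl)-1H-imidazole | CC(C)=CCCC(=O)n1ccnc1 | intermediate (not isolated)
7 | N-methoxy-N,5-dimethylhex-4-enamide | CC(C)=CCCC(=O)N(C)OC | intermediate
8 | [5-(allyloxy)-2,4-dimethoxyphenyl]lithium | [Li]c1cc(OCC=C)c(OC)cc1OC | intermediate (not isolated)
9 | 1-[5-(allyloxy)-2,4-dimethoxyphenyl]-5-methylhex-4-en-1-one | CC(C)=CCCC(=O)c1cc(OCC=C)c(OC)cc1OC | intermediate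
10 | 2,4,6-trifluorobenzoyl chloride | O=C(Cl)c1c(F)cc(F)cc1F | starting material
11 | 1-[5-(allyloxy)-2,4-dimethoxyphenyl]-2-(3-methylbut-2-enyl)-3-(2,4,6-trifluorophenyl)propane-1,3-dione, present in the flask as its lithium enolate | CC(C)=CCC(C(=O)c1cc(OCC=C)c(OC)cc1OC)C(=O)c1c(F)cc(F)cc1F | intermediate (not isolated)
12 | 2-[5-(allyloxy)-2,4-dimethoxyphenyl]-5,7-difluoro-3-(3-methylbut-2-enyl)-4H-chromen-4-one | CC(C)=CCc1c(-c2cc(OCC=C)c(OC)cc2OC)oc2cc(F)cc(F)c2c1=O | intermediate
13 | allyl alcohol (prop-2-en-1-ol) | C=CCO | starting material
14 | 7-(allyloxy)-2-[5-(allyloxy)-2,4-dimethoxyphenyl]-5-fluoro-3-(3-methylbut-2-enyl)-4H-chromen-4-one | CC(C)=CCc1c(-c2cc(OCC=C)c(OC)cc2OC)oc2cc(OCC=C)cc(F)c2c1=O | intermediate (not isolated)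
15 | 5,7-bis(allyloxy)-2-[5-(allyloxy)-2,4-dimethoxyphenyl]-3-(3-methylbut-2-enyl)-4H-chromen-4-one | CC(C)=CCc1c(-c2cc(OCC=C)c(OC)cc2OC)oc2cc(OCC=C)cc(OCC=C)c2c1=O | intermediate
16 | artoindonesianin R, 5,7-dihydroxy-2-(5-hydroxy-2,4-dimethoxyphenyl)-3-(3-methylbut-2-enyl)-4H-chromen-4-one | COc1cc(OC)c(-c2oc3cc(O)cc(O)c3c(=O)c2CC=C(C)C)cc1O | target

## Step count and least certain steps

Total step count: 7. Longest linear sequence: 6 steps (steps 1, 2, 4, 5, 6, 7); step 3 is a one-step side branch.

Step 5 (key step). The most likely failure is acylation of the hindered, α-substituted enolate at oxygen without complete acyl transfer to carbon. The ring closure may also stall, because the lithium chelate of the diketone is a poor oxygen nucleophile in THF; prolonged heating with residual amide base then invites intermolecular attack on the fluorinated ring. The fallback sets out from 9 and 10 and separates the two events. 10 is converted with 1H-benzotriazole and Et3N into 1-(2,4,6-trifluorobenzoyl)-1H-benzotriazole F1, a neutral acyl donor that transfers its acyl group to lithium enolates at carbon. The lithium enolate of 9 is acylated with F1, diketone 11 is isolated, and the ring is closed separately with K2CO3 in DMF, where the potassium enolate is a free oxygen nucleophile. The fallback comes back to the route at 12.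

Step 6. The second substitution may stop short, because the first allyloxy group deactivates ring A. Forcing it invites reversible alkoxide addition at C2 with opening of ring C, and base-induced migration of allyl ethers to propenyl ethers that zerovalent palladium would no longer cleave. The fallback sets out from 12. Sodium allyloxide at room temperature is used only for the easy para substitution, and 14 is isolated. The C5 fluoride is then displaced by the anion of (E)-benzaldoxime (Cs2CO3, DMSO), an α-effect nucleophile of low basicity. This gives the O-aryl oxime F2, which fragments in the flask to benzonitrile and the chelated 5-hydroxy compound 7-(allyloxy)-2-[5-(allyloxy)-2,4-dimethoxyphenyl]-5-hydroxy-3-(3-methylbut-2-enyl)-4H-chromen-4-one F3. F3 is submitted to the conditions of step 7 and the fallback comes back to the route at 16.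

Step 4. Proton transfer from the α-methylene of 7 to the basic, ortho-methoxy-substituted aryllithium 8 may compete with addition, returning reduced arene and unchanged amide. On warming, 8 may also deprotonate the allyl ether next to oxygen. The fallback sets out from 4 and 7. 7 is reduced with iBu2AlH at −78 °C to 5-methylhex-4-enal F4. 8, generated from 4 as in the route, adds to this far more electrophilic carbonyl at −78 °C to give the racemic benzylic alcohol 1-[5-(allyloxy)-2,4-dimethoxyphenyl]-5-methylhex-4-en-1-ol F5. Oxidation of this electron-rich benzylic alcohol with MnO2 in CH2Cl2 comes back to the route at 9.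

Step 7. The π-allyl palladium fragment may return to the ambident phenoxide of the phloroglucinol-type ring A at carbon (C6 or C8) faster than the scavenger captures it. Cleavage of the chelated C5 ether may also lag. The fallback sets out from 15 and avoids π-allyl intermediates. The three allyl ethers are isomerised with hydrogen-activated [Ir(cod)(PMePh2)2]PF6 in THF to the tris[(E)-prop-1-enyl] ether F6; the trisubstituted prenyl alkene does not migrate under these conditions. The enol ethers are then hydrolysed with dilute aqueous HCl in acetone at room temperature, releasing propanal, and the fallback comes back to the route at 16.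

## Further compounds

F1 | step 5 | 1-(2,4,6-trifluorobenzoyl)-1H-benzotriazole | O=C(c1c(F)cc(F)cc1F)n1nnc2ccccc12
F2 | step 6 | (E)-benzaldehyde O-{7-(allyloxy)-2-[5-(allyloxy)-2,4-dimethoxyphenyl]-3-(3-methylbut-2-enyl)-4-oxo-4H-chromen-5-yl}oxime | CC(C)=CCc1c(-c2cc(OCC=C)c(OC)cc2OC)oc2cc(OCC=C)cc(O/N=C/c3ccccc3)c2c1=O
F3 | step 6 | 7-(allyloxy)-2-[5-(allyloxy)-2,4-dimethoxyphenyl]-5-hydroxy-3-(3-methylbut-2-enyl)-4H-chromen-4-one | CC(C)=CCc1c(-c2cc(OCC=C)c(OC)cc2OC)oc2cc(OCC=C)cc(O)c2c1=O
F4 | step 4 | 5-methylhex-4-enal | CC(C)=CCCC=O
F5 | step 4 | 1-[5-(allyloxy)-2,4-dimethoxyphenyl]-5-methylhex-4-en-1-ol (racemic) | CC(C)=CCCC(O)c1cc(OCC=C)c(OC)cc1OC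
F6 | step 7 | 2-{2,4-dimethoxy-5-[(E)-prop-1-enyloxy]phenyl}-3-(3-methylbut-2-enyl)-5,7-bis[(E)-prop-1-enyloxy]-4H-chromen-4-one | C/C=C/Oc1cc(O/C=C/C)c2c(c1)oc(-c1cc(O/C=C/C)c(OC)cc1OC)c(CC=C(C)C)c2=O
A1 | alternative 1 | 5,7-bis(methoxymethoxy)-4H-chromen-4-one | O=c1ccoc2cc(OCOC)cc(OCOC)c12
A2 | alternative 1 | [2,4-dimethoxy-5-(methoxymethoxy)phenyl]magnesium bromide | Br[Mg]c1cc(OCOC)c(OC)cc1OC
A3 | alternative 1 | prenyl bromide (1-bromo-3-methylbut-2-ene) | CC(C)=CCBr
A4 | alternative 1 | trans-2-[2,4-dimethoxy-5-(methoxymethoxy)phenyl]-5,7-bis(methoxymethoxy)-3-(3-methylbut-2-enyl)chroman-4-one (racemic, one enantiomer drawn) | O=C1[C@H](CC=C(C)C)[C@@H](c3cc(OCOC)c(OC)cc3OC)Oc2cc(OCOC)cc(OCOC)c12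
A5 | alternative 2 | 2-{[1-(2,4-dimethoxy-5-(methoxymethoxy)phenyl)-5-methylhex-4-en-2-yn-1-yl]oxy}-4,6-bis(methoxymethoxy)benzaldehyde (racemic) | CC(C)=CC#CC(Oc1cc(OCOC)cc(OCOC)c1C=O)c1cc(OCOC)c(OC)cc1OC
A6 | alternative 2 | (E)-2-[2,4-dimethoxy-5-(methoxymethoxy)phenyl]-5,7-bis(methoxymethoxy)-3-(3-methylbut-2-enylidene)chroman-4-one (racemic) | CC(C)=C/C=C1/C(=O)c2c(OCOC)cc(OCOC)cc2OC1c1cc(OCOC)c(OC)cc1OC
A7 | alternative 3 | 6-(2-diazoacetyl)-2-[2,4-dimethoxy-5-(triisopropylsilyloxy)phenyl]-3-(3-methylbut-2-enyl)-4H-pyran-4-one | COc1cc(OC)c(-c2oc(C(=O)C=[N+]=[N-])cc(=O)c2CC=C(C)C)cc1O[Si](C(C)C)(C(C)C)C(C)C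
A8 | alternative 3 | triisopropyl{[(trimethylsilyl)ethynyl]oxy}silane | C[Si](C)(C)C#CO[Si](C(C)C)(C(C)C)C(C)C
A9 | alternative 3 | 2-[2,4-dimethoxy-5-(triisopropylsilyloxy)phenyl]-5-hydroxy-3-(3-methylbut-2-enyl)-7-(triisopropylsilyloxy)-6-(trimethylsilyl)-4H-chromen-4-one | COc1cc(OC)c(-c2oc3cc(O[Si](C(C)C)(C(C)C)C(C)C)c([Si](C)(C)C)c(O)c3c(=O)c2CC=C(C)C)cc1O[Si](C(C)C)(C(C)C)C(C)C
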